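## Retrosynthetic overview
1. Target 19 ⇒ MOM ether 18; the angelate, the allylic acetate and the aryl acetyl (from Ar–Br by Stille coupling) are late functional-group operations.
2. The CH2OAc carbon ⇒ one-carbon Matteson homologation/oxidation of an alkenyl–Bpin (8 → 11).
3. The dihydrofuran ring, the C2–C3 bond and both stereocentres ⇒ a new Cu-catalysed enantioselective borylative cyclisation of allenyl ether aldehyde 5. This is the only ring-forming step; the benzene ring is bought.
4. 5 ⇒ propargyl ether 4 ⇒ 5-bromo-2,4-dihydroxybenzaldehyde 1 + propargyl bromide 3.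

Assumption: the (2R,3R) centres of the given SMILES correspond to the 2,3-cis isomer (worked out from the SMILES); the sense of induction of the new Cu step is unknown, so (S,S)-Ph-BPE is written and the (R,R) ligand is used instead if it gives the (2S,3S) series.

## Route

Step 1
Reactants: 1 5-bromo-2,4-dihydroxybenzaldehyde
Product: 2 5-bromo-2-hydroxy-4-(methoxymethoxy)benzaldehyde
Conditions: MOMCl (1.1 equiv), i-Pr2NEt, CH2Cl2, 0 °C to rt
Reagents that add atoms: chloromethyl methyl ether (MOMCl), COCCl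
Why: Williamson-type O-alkylation goes selectively at the free, more acidic 4-OH (para to CHO) because the 2-OH is locked in a hydrogen bond to the aldehyde.

Step 2
Reactants: 2 5-bromo-2-hydroxy-4-(methoxymethoxy)benzaldehyde; 3 propargyl bromide
Product: 4 5-bromo-4-(methoxymethoxy)-2-(prop-2-yn-1-yloxy)benzaldehyde
Conditions: K2CO3, DMF, rt
Reagents that add atoms: none
Why: Williamson ether synthesis, in which carbonate in DMF deprotonates the remaining chelated phenol and the phenoxide displaces bromide from the unhindered propargylic carbon.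

Step 3
Reactants: 4 5-bromo-4-(methoxymethoxy)-2-(prop-2-yn-1-yloxy)benzaldehyde
Product: 5 5-bromo-4-(methoxymethoxy)-2-(propa-1,2-dien-1-yloxy)benzaldehyde
Conditions: KOt-Bu (0.3 equiv), THF, 0 °C, 30 min; basic alumina filtration
Reagents that add atoms: none
Why: Base-catalysed propargyl-to-allenyl prototropic isomerisation of an aryl propargyl ether, which stops at the aryloxyallene under catalytic t-BuOK and is tolerated by the non-enolisable aldehyde.

Step 4
Reactants: 5 5-bromo-4-(methoxymethoxy)-2-(propa-1,2-dien-1-yloxy)benzaldehyde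
Product: 7 (2R,3R)-5-bromo-6-(methoxymethoxy)-2-[1-(4,4,5,5-tetramethyl-1,3,2-dioxaborolan-2-yl)ethenyl]-2,3-dihydro-1-benzofuran-3-ol (2,3-cis), via O-boryl borate ester 6 (not isolated)
Conditions: CuCl (5 mol %), (S,S)-Ph-BPE (6 mol %), NaOt-Bu (10 mol %), B2pin2 (1.1 equiv), THF, −20 °C; aq NH4Cl
Reagents that add atoms: bis(pinacolato)diboron (B2pin2), CC1(C)OB(OC1(C)C)B1OC(C)(C)C(C)(C)O1
Why: Proposed new method: L*Cu–Bpin should add syn across the terminal (less hindered, less electron-rich) C=C of the aryloxyallene, anti to OAr and with boron on the central carbon, giving a (Z)-γ-aryloxy-β-boryl allylcopper whose CH2–Cu end sits next to the ortho aldehyde; γ-addition through a closed six-membered chair (OAr axial, aryl equatorial, the only arrangement of the Z-allylcopper that the three-atom tether allows) forms C2–C3 and closes the dihydrofuran ring cis, the chiral bisphosphine on copper selects the face pair that gives (2R,3R), and Cu–O/B–B σ-bond metathesis releases borate 6 and regenerates Cu–Bpin; the closest known reaction types are the Cu–bisphosphine-catalysed enantioselective three-component borylative allylation of aldehydes and ketones with allenes and B2pin2 and CuH couplings of alkoxyallenes with ketones, neither shown for an O-tethered allenyl ether closing a dihydrobenzofuran-3-ol.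

Step 5
Reactants: 7 (2R,3R)-5-bromo-6-(methoxymethoxy)-2-[1-(4,4,5,5-tetramethyl-1,3,2-dioxaborolan-2-yl)ethenyl]-2,3-dihydro-1-benzofuran-3-ol
Product: 8 {[(2R,3R)-5-bromo-6-(methoxymethoxy)-2-[1-(4,4,5,5-tetramethyl-1,3,2-dioxaborolan-2-yl)ethenyl]-2,3-dihydro-1-benzofuran-3-yl]oxy}triethylsilane
Conditions: TESCl, imidazole, DMAP (cat.), DMF, 0 °C to rt
Reagents that add atoms: chlorotriethylsilane (TESCl), CC[Si](Cl)(CC)CC
Why: Standard silylation of the secondary alcohol (retention at C3), which removes the acidic OH and prevents alkoxide–boron chelation in the homologation.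

Step 6
Reactants: 8 {[(2R,3R)-5-bromo-6-(methoxymethoxy)-2-[1-(4,4,5,5-tetramethyl-1,3,2-dioxaborolan-2-yl)ethenyl]-2,3-dihydro-1-benzofuran-3-yl]oxy}triethylsilane
Product: 11 2-[(2R,3R)-5-bromo-6-(methoxymethoxy)-3-(triethylsilyloxy)-2,3-dihydro-1-benzofuran-2-yl]prop-2-en-1-ol, via chloromethyl ate complex 9 (not isolated), via allyl boronate 10 (not isolated)
Conditions: ICH2Cl (1.5 equiv), n-BuLi (1.4 equiv, added last), THF, −78 °C to rt; then 3 M NaOH, 30 % H2O2, 0 °C
Reagents that add atoms: chloroiodomethane, ClCI; hydrogen peroxide, OO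
Why: Matteson homologation (LiCH2Cl made in situ by I/Li exchange, which is much faster than Ar–Br exchange, adds to boron and the alkenyl group undergoes 1,2-metallate shift with loss of chloride) followed by non-transposing oxidation of the allyl C–B bond gives the 2-substituted allylic alcohol without touching C2 or C3.

Step 7
Reactants: 11 2-[(2R,3R)-5-bromo-6-(methoxymethoxy)-3-(triethylsilyloxy)-2,3-dihydro-1-benzofuran-2-yl]prop-2-en-1-ol
Product: 13 1-[(2R,3R)-2-(3-hydroxyprop-1-en-2-yl)-6-(methoxymethoxy)-3-(triethylsilyloxy)-2,3-dihydro-1-benzofuran-5-yl]ethan-1-one, via aryl enol ether 12 (not isolated)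
Conditions: tributyl(1-ethoxyvinyl)stannane (1.5 equiv), PdCl2(PPh3)2 (5 mol %), toluene, 90 °C; then 0.5 M aq HCl, THF, 0 °C, 15 min
Reagents that add atoms: tributyl(1-ethoxyvinyl)stannane, CCCC[Sn](CCCC)(CCCC)C(=C)OCC; water, O
Why: Migita–Kosugi–Stille coupling of the aryl bromide with an acetyl-anion equivalent, then enol ether hydrolysis under acid mild and brief enough to keep the TES and MOM ethers, installs the acetyl group before any Pd-labile allylic acetate exists.

Step 8
Reactants: 13 1-[(2R,3R)-2-(3-hydroxyprop-1-en-2-yl)-6-(methoxymethoxy)-3-(triethylsilyloxy)-2,3-dihydro-1-benzofuran-5-yl]ethan-1-one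
Product: 14 2-[(2R,3R)-5-acetyl-6-(methoxymethoxy)-3-(triethylsilyloxy)-2,3-dihydro-1-benzofuran-2-yl]prop-2-en-1-yl acetate
Conditions: Ac2O, pyridine, DMAP (cat.), CH2Cl2, 0 °C
Reagents that add atoms: acetic anhydride, CC(=O)OC(C)=O
Why: DMAP-catalysed acylation of the only free hydroxyl, the primary allylic one.

Step 9
Reactants: 14 2-[(2R,3R)-5-acetyl-6-(methoxymethoxy)-3-(triethylsilyloxy)-2,3-dihydro-1-benzofuran-2-yl]prop-2-en-1-yl acetate
Product: 15 2-[(2R,3R)-5-acetyl-3-hydroxy-6-(methoxymethoxy)-2,3-dihydro-1-benzofuran-2-yl]prop-2-en-1-yl acetate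
Conditions: HF·pyridine, pyridine, THF, 0 °C
Reagents that add atoms: none
Why: Buffered fluoride desilylation cleaves the TES ether at silicon (retention at C3) and leaves the acetate, the MOM ether and the acid-sensitive benzylic alcohol intact.

Step 10
Reactants: 15 2-[(2R,3R)-5-acetyl-3-hydroxy-6-(methoxymethoxy)-2,3-dihydro-1-benzofuran-2-yl]prop-2-en-1-yl acetate; 16 angelic acid
Product: 18 (2R,3R)-2-(3-acetoxyprop-1-en-2-yl)-5-acetyl-6-(methoxymethoxy)-2,3-dihydro-1-benzofuran-3-yl (2Z)-2-methylbut-2-enoate, via angelic 2,4,6-trichlorobenzoic anhydride 17 (not isolated)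
Conditions: 16, 2,4,6-trichlorobenzoyl chloride, Et3N, toluene, rt, 2 h; then 15, 75 °C (no DMAP)
Reagents that add atoms: none
Why: Yamaguchi-type mixed-anhydride esterification, in which the alcohol attacks the unshielded angeloyl carbonyl and the absence of a nucleophilic catalyst avoids addition–elimination isomerisation of the Z-alkene to the tiglate; O-acylation keeps the C3 configuration.

Step 11
Reactants: 18 (2R,3R)-2-(3-acetoxyprop-1-en-2-yl)-5-acetyl-6-(methoxymethoxy)-2,3-dihydro-1-benzofuran-3-yl (2Z)-2-methylbut-2-enoate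
Product: 19 (2R,3R)-2-(3-acetoxyprop-1-en-2-yl)-5-acetyl-6-hydroxy-2,3-dihydro-1-benzofuran-3-yl (2Z)-2-methylbut-2-enoate (CNP0323250.1)
Conditions: NaHSO4·SiO2, CH2Cl2, rt
Reagents that add atoms: none
Why: Mild heterogeneous acid-catalysed acetal cleavage, where the aryl MOM ether ortho to the acetyl group is lost readily (the freed phenol is hydrogen-bonded to the ketone) while the benzylic angelate and allylic acetate are not ionised.

## Compound list
1 | 5-bromo-2,4-dihydroxybenzaldehyde | O=Cc1cc(Br)c(O)cc1O | starting material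
2 | 5-bromo-2-hydroxy-4-(methoxymethoxy)benzaldehyde | O=Cc1cc(Br)c(OCOC)cc1O | intermediate
3 | propargyl bromide (3-bromoprop-1-yne) | C#CCBr | starting material
4 | 5-bromo-4-(methoxymethoxy)-2-(prop-2-yn-1-yloxy)benzaldehyde | O=Cc1cc(Br)c(OCOC)cc1OCC#C | intermediate
5 | 5-bromo-4-(methoxymethoxy)-2-(propa-1,2-dien-1-yloxy)benzaldehyde | O=Cc1cc(Br)c(OCOC)cc1OC=C=C | intermediate
6 | 2-{[(2R,3R)-5-bromo-6-(methoxymethoxy)-2-[1-(4,4,5,5-tetramethyl-1,3,2-dioxaborolan-2-yl)ethenyl]-2,3-dihydro-1-benzofuran-3-yl]oxy}-4,4,5,5-tetramethyl-1,3,2-dioxaborolane (cis; not isolated) | C=C(B3OC(C)(C)C(C)(C)O3)[C@H]1Oc2cc(OCOC)c(Br)cc2[C@H]1OB4OC(C)(C)C(C)(C)O4 | intermediate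
7 | (2R,3R)-5-bromo-6-(methoxymethoxy)-2-[1-(4,4,5,5-tetramethyl-1,3,2-dioxaborolan-2-yl)ethenyl]-2,3-dihydro-1-benzofuran-3-ol (cis) | C=C(B3OC(C)(C)C(C)(C)O3)[C@H]1Oc2cc(OCOC)c(Br)cc2[C@H]1O | intermediate
8 | {[(2R,3R)-5-bromo-6-(methoxymethoxy)-2-[1-(4,4,5,5-tetramethyl-1,3,2-dioxaborolan-2-yl)ethenyl]-2,3-dihydro-1-benzofuran-3-yl]oxy}triethylsilane | C=C(B3OC(C)(C)C(C)(C)O3)[C@H]1Oc2cc(OCOC)c(Br)cc2[C@H]1O[Si](CC)(CC)CC | intermediate
9 | lithium (chloromethyl){1-[(2R,3R)-5-bromo-6-(methoxymethoxy)-3-(triethylsilyloxy)-2,3-dihydro-1-benzofuran-2-yl]ethenyl}(pinacolato)borate (not isolated) | [Li+].ClC[B-]3(OC(C)(C)C(C)(C)O3)C(=C)[C@H]1Oc2cc(OCOC)c(Br)cc2[C@H]1O[Si](CC)(CC)CC | intermediate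
10 | 2-{2-[(2R,3R)-5-bromo-6-(methoxymethoxy)-3-(triethylsilyloxy)-2,3-dihydro-1-benzofuran-2-yl]prop-2-en-1-yl}-4,4,5,5-tetramethyl-1,3,2-dioxaborolane (not isolated) | C=C(CB3OC(C)(C)C(C)(C)O3)[C@H]1Oc2cc(OCOC)c(Br)cc2[C@H]1O[Si](CC)(CC)CC | intermediate
11 | 2-[(2R,3R)-5-bromo-6-(methoxymethoxy)-3-(triethylsilyloxy)-2,3-dihydro-1-benzofuran-2-yl]prop-2-en-1-ol | C=C(CO)[C@H]1Oc2cc(OCOC)c(Br)cc2[C@H]1O[Si](CC)(CC)CC | intermediate
12 | 2-[(2R,3R)-5-(1-ethoxyethenyl)-6-(methoxymethoxy)-3-(triethylsilyloxy)-2,3-dihydro-1-benzofuran-2-yl]prop-2-en-1-ol (not isolated) | C=C(CO)[C@H]1Oc2cc(OCOC)c(C(=C)OCC)cc2[C@H]1O[Si](CC)(CC)CC | intermediate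
13 | 1-[(2R,3R)-2-(3-hydroxyprop-1-en-2-yl)-6-(methoxymethoxy)-3-(triethylsilyloxy)-2,3-dihydro-1-benzofuran-5-yl]ethan-1-one | C=C(CO)[C@H]1Oc2cc(OCOC)c(C(C)=O)cc2[C@H]1O[Si](CC)(CC)CC | intermediate
14 | 2-[(2R,3R)-5-acetyl-6-(methoxymethoxy)-3-(triethylsilyloxy)-2,3-dihydro-1-benzofuran-2-yl]prop-2-en-1-yl acetate | C=C(COC(C)=O)[C@H]1Oc2cc(OCOC)c(C(C)=O)cc2[C@H]1O[Si](CC)(CC)CC | intermediate
15 | 2-[(2R,3R)-5-acetyl-3-hydroxy-6-(methoxymethoxy)-2,3-dihydro-1-benzofuran-2-yl]prop-2-en-1-yl acetate | C=C(COC(C)=O)[C@H]1Oc2cc(OCOC)c(C(C)=O)cc2[C@H]1O | intermediate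
16 | angelic acid, (2Z)-2-methylbut-2-enoic acid | C/C=C(/C)C(=O)O | starting material
17 | (2Z)-2-methylbut-2-enoic 2,4,6-trichlorobenzoic anhydride (not isolated) | C/C=C(/C)C(=O)OC(=O)c1c(Cl)cc(Cl)cc1Cl | intermediate
18 | (2R,3R)-2-(3-acetoxyprop-1-en-2-yl)-5-acetyl-6-(methoxymethoxy)-2,3-dihydro-1-benzofuran-3-yl (2Z)-2-methylbut-2-enoate | C=C(COC(C)=O)[C@H]1Oc2cc(OCOC)c(C(C)=O)cc2[C@H]1OC(=O)/C(C)=C\C | intermediate
19 | (2R,3R)-2-(3-acetoxyprop-1-en-2-yl)-5-acetyl-6-hydroxy-2,3-dihydro-1-benzofuran-3-yl (2Z)-2-methylbut-2-enoate (CNP0323250.1) | C=C(COC(C)=O)[C@H]1Oc2cc(O)c(C(C)=O)cc2[C@H]1OC(=O)/C(C)=C\C | target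

## Step count and risks
Total steps: 11. Longest linear sequence: 11 steps (1 → 19; 3 and 16 are bought).

The three steps most likely to fail are 4, 6 and 10.

Step 4 is the proposed new reaction. It may give low ee, the trans isomer, or direct Cu–B addition to the aldehyde. The fallback uses known chemistry, sets out from 5 and comes back at 7. Pt(dba)2/PCy3-catalysed diboration of the terminal allene C=C of 5 with B2pin2 (toluene, 50 °C) gives 5-bromo-2-{[(1Z)-2,3-bis(4,4,5,5-tetramethyl-1,3,2-dioxaborolan-2-yl)prop-1-en-1-yl]oxy}-4-(methoxymethoxy)benzaldehyde F1. Its allylboronate adds in the same flask to the ortho aldehyde through a closed chair transition state (uncatalysed allylboration). This gives the cis borate as a racemate, that is 6 together with its (2S,3S) enantiomer F2. Aqueous work-up gives the racemic cis alcohol, that is 7 together with (2S,3S)-5-bromo-6-(methoxymethoxy)-2-[1-(4,4,5,5-tetramethyl-1,3,2-dioxaborolan-2-yl)ethenyl]-2,3-dihydro-1-benzofuran-3-ol F3. A lipase kinetic resolution follows (immobilised lipase chosen by screening so that the unwanted antipode reacts, vinyl acetate, MTBE, 35 °C, run past 50 % conversion). It converts F3 into the (2S,3S)-acetate F4, and the unreacted alcohol 7 is separated by chromatography and carried on from 7.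

Step 6 may fail through Ar–Br/Li exchange, butyl ate-complex formation, or slow attack on the hindered alkenyl boronate. The fallback sets out from 8 and comes back at 11. Iododeboronation of 8 (NaOMe, MeOH–THF, 0 °C, then I2) gives {[(2S,3R)-5-bromo-2-(1-iodoethenyl)-6-(methoxymethoxy)-2,3-dihydro-1-benzofuran-3-yl]oxy}triethylsilane F5; the geometry is unchanged and the C2 descriptor changes only because iodine raises the priority of the vinyl carbon. A Stille hydroxymethylation with (tributylstannyl)methanol (Pd2(dba)3, AsPh3, dioxane, 60 °C) then reacts at the alkenyl iodide in preference to the electron-rich aryl bromide and gives 11 without any organolithium.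

Step 10 may fail through Z-to-E isomerisation to the tiglate, sluggish acylation of the hindered cis alcohol, or elimination to the benzofuran on heating. The fallback sets out from 15 and comes back at 18. Steglich esterification of 15 with 2-[bis(2-methylphenoxy)phosphoryl]propanoic acid (DCC, DMAP, CH2Cl2, 0 °C; no alkene is present to isomerise) gives (2R,3R)-2-(3-acetoxyprop-1-en-2-yl)-5-acetyl-6-(methoxymethoxy)-2,3-dihydro-1-benzofuran-3-yl 2-[bis(2-methylphenoxy)phosphoryl]propanoate F6 as a mixture of epimers at the phosphorus-bearing carbon. An Ando-type Z-selective Horner–Wadsworth–Emmons reaction with acetaldehyde (NaH or NaI/DBU, THF, −78 to 0 °C) then builds the angelate double bond on the molecule and gives 18.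

## Further compounds
F1 | step 4 | 5-bromo-2-{[(1Z)-2,3-bis(4,4,5,5-tetramethyl-1,3,2-dioxaborolan-2-yl)prop-1-en-1-yl]oxy}-4-(methoxymethoxy)benzaldehyde | O=Cc1cc(Br)c(OCOC)cc1O/C=C(/B2OC(C)(C)C(C)(C)O2)CB3OC(C)(C)C(C)(C)O3
F2 | step 4 | 2-{[(2S,3S)-5-bromo-6-(methoxymethoxy)-2-[1-(4,4,5,5-tetramethyl-1,3,2-dioxaborolan-2-yl)ethenyl]-2,3-dihydro-1-benzofuran-3-yl]oxy}-4,4,5,5-tetramethyl-1,3,2-dioxaborolane (enantiomer of 6) | C=C(B3OC(C)(C)C(C)(C)O3)[C@@H]1Oc2cc(OCOC)c(Br)cc2[C@@H]1OB4OC(C)(C)C(C)(C)O4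
F3 | step 4 | (2S,3S)-5-bromo-6-(methoxymethoxy)-2-[1-(4,4,5,5-tetramethyl-1,3,2-dioxaborolan-2-yl)ethenyl]-2,3-dihydro-1-benzofuran-3-ol (enantiomer of 7) | C=C(B3OC(C)(C)C(C)(C)O3)[C@@H]1Oc2cc(OCOC)c(Br)cc2[C@@H]1O
F4 | step 4 | (2S,3S)-5-bromo-6-(methoxymethoxy)-2-[1-(4,4,5,5-tetramethyl-1,3,2-dioxaborolan-2-yl)ethenyl]-2,3-dihydro-1-benzofuran-3-yl acetate | C=C(B3OC(C)(C)C(C)(C)O3)[C@@H]1Oc2cc(OCOC)c(Br)cc2[C@@H]1OC(C)=O
F5 | step 6 | {[(2S,3R)-5-bromo-2-(1-iodoethenyl)-6-(methoxymethoxy)-2,3-dihydro-1-benzofuran-3-yl]oxy}triethylsilane | C=C(I)[C@H]1Oc2cc(OCOC)c(Br)cc2[C@H]1O[Si](CC)(CC)CC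
F6 | step 10 | (2R,3R)-2-(3-acetoxyprop-1-en-2-yl)-5-acetyl-6-(methoxymethoxy)-2,3-dihydro-1-benzofuran-3-yl 2-[bis(2-methylphenoxy)phosphoryl]propanoate | C=C(COC(C)=O)[C@H]1Oc2cc(OCOC)c(C(C)=O)cc2[C@H]1OC(=O)C(C)P(=O)(Oc3ccccc3C)Oc4ccccc4C
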